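Atom numbers used below are those of the flavanone skeleton of the target 20 (O1, C2, C3, C4, C4a, C5–C8, C8a); ring A is the benzo ring, ring C the pyranone ring. Descriptor check: the SMILES encodes (2S) (O1 > aryl > C3 > H).

## The problem

The target is a (2S)-flavanone whose ring A is a 1,2,3,4-tetrasubstituted benzene: C4a carries the C4 carbonyl, C8a the ring oxygen O1, C8 the prenyl group and C7 a free hydroxyl. Putting the prenyl group at C8, between two oxygens, and not at C6 is a regiochemical problem for any electrophilic substitution of a resorcinol-type ring. The only stereocentre, C2, is benzylic, oxygen-bound and β to the ketone. Base opens ring C by retro-oxa-Michael reaction, and strong acid can ionise C2–O1, helped by the para oxygen of the chromene; no second stereocentre exists to control or restore C2. The prenyl olefin next to a phenol and the 2,2-dimethylchromene rule out strong acid, electrophilic halogen, sulfur or oxygen reagents, hydrogenation and strong oxidants, so late deprotection is costly. The feature that opens a different plan is in ring A itself: C5–C6–C7(O)–C8 is a four-carbon unit with oxygen on its third carbon, the imprint of a 1-alkoxy-3-silyloxydiene. It is joined to C4a=C8a, which inside ring C is the double bond of a β-alkoxy enone (C4a α to C4=O, C8a on O1). The prenyl-bearing C8 is the nucleophilic diene terminus and C8a the electrophilic enone β-carbon, so ring A can be built last, by cycloaddition, onto an enantiopure ring C.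

## Retrosynthesis

**20 ⇒ 11 + 16.** The bonds C8–C8a and C4a–C5 are cut, with methanol returned across C5/C6 and benzenesulfenic acid across C4a/C8a. Cuts at O1–C2 or C2–aryl leave ring A intact and so leave the C8 regiochemistry unsolved. This cut removes the whole benzene ring: 11 is a monocyclic dihydropyranone that already holds C2, and 16 is an achiral open-chain diene that carries the prenyl group. The forward reaction must be regioselective, must aromatise by two eliminations without an oxidant, and must stay acidic to neutral; it releases the phenol unprotected as the last step.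

**11 ⇒ 9.** The bonds O1–C6 and C5–C6 of the pyranone are cut; C6 becomes a one-carbon unit from a formamide acetal. Introducing sulfur after ring closure would need an electrophilic sulfur reagent such as PhSCl, which the chromene olefin would not survive. In 9 the sulfur already sits on the right carbon and the C2–O bond is never broken. The forward step must condense at the CH2 between carbonyl and sulfoxide and close the ring by O-attack without dehydrating the carbinol.

**9 ⇒ 6 + 7 (through 8).** The bond between the ketone carbon and CH2S is cut. An ester and a sulfinyl carbanion are the simplest partners; the forward step must tolerate the free carbinol as its lithium alkoxide.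

**6 ⇒ 5 ⇒ 4.** The C2–H bond is cut (ketone reduction), then the bond between the ketone α-carbon and the ester carbon. Setting C2 on an open-chain aryl ketone by catalyst-controlled hydrogen transfer is irreversible and leaves both olefins alone. Compound 5 is achiral and is one condensation away from 4.

**4 ⇒ 3 ⇒ 1 + 2.** The chromene ring is opened to an aryl 1,1-dimethylpropargyl ether, then the ether C–O bond is cut. With the para position blocked, the rearrangement can give only one chromene.

**16 ⇒ 15 ⇒ 12 + 13 (through 14).** The Si–O bond is cut, then the C4–C5 bond of the chain. Compound 12 has a single enolisable position, so the prenyl group can enter only at the future C8.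

## Roads not taken

**Alternative 1:** cut O1–C2 and the C2–C3 olefin precursor, the route most chemists would draw first. Forward key step: enantioselective intramolecular oxa-Michael addition of 2'-hydroxychalcone A1, made by Claisen–Schmidt condensation. The chosen plan is better on three counts:
- The acetophenone half needs C-prenylation of a resorcinol ring, which is expected to give C3, C5 and O-alkylation together.
- The ring closure is reversible under the conditions that promote it, so C2 is set under equilibrium, and an unactivated chalcone binds a chiral catalyst poorly.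
- The 7-hydroxyl needs a protecting group that is removed by acid next to the prenyl group.

In the chosen plan C8 is fixed by construction, C2 is set irreversibly, and no protecting group is used.

**Alternative 2:** cut the C2–aryl bond. Forward key step: enantioselective 1,4-addition of boronic acid A3 to chromone A2 under palladium or rhodium catalysis. This is convergent and sets C2 well, but A2 carries the same C8 prenylation problem, its 7-oxygen makes the chromone a weaker acceptor, and protection and deprotection return. The chosen plan builds the substitution pattern that this plan must buy.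

**Alternative 3:** keep ring A saturated and aromatise late. 2-Prenylcyclohexane-1,3-dione A4 fixes the prenyl group between the two oxygens; its vinylogous ester is cinnamoylated at C4a, closed by oxa-Michael addition to A5 and dehydrogenated. This solves C8 as the chosen plan does, but has three drawbacks:
- Aromatisation needs an oxidant (a quinone or palladium) in the presence of the prenyl group, the chromene and the benzylic C2–H.
- C2 again arises from a reversible oxa-Michael step.
- The 7-oxygen ends as an ether that must be cleaved.

The chosen plan carries both leaving groups in the precursors and aromatises by elimination.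

Key step: step 9

Remark: methyl phenyl sulfoxide 7 is used as the racemate, so 9, 10, 11, 17 and 18 are mixtures of epimers at sulfur (17 and 18 also at the transient ring carbons); all these centres are erased in step 9.

## Route

Step 1
Reactants: 1 4-hydroxyacetophenone; 2 3-chloro-3-methylbut-1-yne
Product: 3 1-{4-[(2-methylbut-3-yn-2-yl)oxy]phenyl}ethan-1-one
Conditions: K2CO3, KI (cat.), CuI (cat.), acetone, reflux
Reagents that add atoms: none
Why: Copper-assisted O-alkylation of a phenol by a tertiary propargylic chloride, the standard entry to aryl 1,1-dimethylpropargyl ethers.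

Step 2
Reactants: 3 1-{4-[(2-methylbut-3-yn-2-yl)oxy]phenyl}ethan-1-one
Product: 4 1-(2,2-dimethyl-2H-chromen-6-yl)ethan-1-one
Conditions: N,N-diethylaniline, 190 °C
Reagents that add atoms: none
Why: Aryl propargyl ether Claisen rearrangement, 1,5-hydrogen shift and oxa-6π electrocyclisation; the para acetyl group leaves two equivalent ortho positions, so only the 6-substituted chromene can form.

Step 3
Reactants: 4 1-(2,2-dimethyl-2H-chromen-6-yl)ethan-1-one
Product: 5 ethyl 3-(2,2-dimethyl-2H-chromen-6-yl)-3-oxopropanoate
Conditions: NaH, (EtO)2CO, THF, reflux; then AcOH, H2O, 0 °C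
Reagents that add atoms: diethyl carbonate, CCOC(=O)OCC
Why: Crossed Claisen condensation of a methyl ketone enolate with a carbonate, driven by formation of the β-keto ester enolate; the chromene is inert to base.

Step 4
Reactants: 5 ethyl 3-(2,2-dimethyl-2H-chromen-6-yl)-3-oxopropanoate
Product: 6 ethyl (3S)-3-(2,2-dimethyl-2H-chromen-6-yl)-3-hydroxypropanoate
Conditions: RuCl[(S,S)-TsDPEN](p-cymene) (1 mol %), HCO2H/Et3N (5:2), DMF, 30 °C
Reagents that add atoms: none
Why: Noyori asymmetric transfer hydrogenation of an aryl ketone; the (S,S)-catalyst delivers hydride to the Re face as it does for acetophenone, which here gives the (3S)-carbinol (O > aryl > CH2), the future C2, and the metal hydride leaves both olefins alone.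

Step 5
Reactants: 6 ethyl (3S)-3-(2,2-dimethyl-2H-chromen-6-yl)-3-hydroxypropanoate; 7 methyl phenyl sulfoxide
Product: 9 (4S)-4-(2,2-dimethyl-2H-chromen-6-yl)-4-hydroxy-1-(phenylsulfinyl)butan-2-one, via (phenylsulfinyl)methyllithium 8 (not isolated)
Conditions: 7 (3.3 equiv), LDA (3.2 equiv), THF, −78 °C; then 6, −78 to −20 °C; aq. NH4Cl
Reagents that add atoms: none
Why: Claisen-type acylation of an α-sulfinyl carbanion by an ester, the standard β-keto sulfoxide synthesis; the first equivalent of 8 turns the carbinol into its lithium alkoxide, the product is held as its enolate so no second addition occurs, and no bond to the stereocentre is touched.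

Step 6
Reactants: 9 (4S)-4-(2,2-dimethyl-2H-chromen-6-yl)-4-hydroxy-1-(phenylsulfinyl)butan-2-one
Product: 11 (2S)-2-(2,2-dimethyl-2H-chromen-6-yl)-5-(phenylsulfinyl)-2,3-dihydro-4H-pyran-4-one, via enaminone 10 (not isolated)
Conditions: Me2NCH(OMe)2 (1.5 equiv), CH2Cl2, rt; then AcOH (2 equiv), rt
Reagents that add atoms: N,N-dimethylformamide dimethyl acetal, COC(OC)N(C)C
Why: Condensation of the formamide acetal at the CH2 flanked by carbonyl and sulfoxide, then 6-endo addition of the hydroxyl to the enaminone carbon and loss of dimethylamine, as in chromone synthesis from 2-hydroxyaryl β-keto sulfoxides and dihydropyranone synthesis from δ-hydroxy β-keto esters; the C2–O bond is retained, so the (S) configuration is carried over.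

Step 7
Reactants: 12 (3E)-4-methoxybut-3-en-2-one; 13 1-bromo-3-methylbut-2-ene
Product: 15 (1E)-1-methoxy-7-methylocta-1,6-dien-3-one, via lithium dienolate 14 (not isolated)
Conditions: LDA, THF, −78 °C; then 13, DMPU, −78 to −30 °C
Reagents that add atoms: none
Why: Kinetic deprotonation at the only enolisable position (the methyl group) and SN2 alkylation of the cross-conjugated enolate at the primary carbon of the allylic bromide.

Step 8
Reactants: 15 (1E)-1-methoxy-7-methylocta-1,6-dien-3-one
Product: 16 (1E,3Z)-1-methoxy-7-methyl-3-[(trimethylsilyl)oxy]octa-1,3,6-triene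
Conditions: TMSOTf, Et3N, Et2O, 0 °C
Reagents that add atoms: trimethylsilyl trifluoromethanesulfonate, C[Si](C)(C)OS(=O)(=O)C(F)(F)F
Why: Soft enolisation and O-silylation, the usual preparation of 1-methoxy-3-silyloxydienes; the (Z)-enol ether should prevail because the chain then lies anti to the methoxyvinyl group, which places it outside in the s-cis diene as the cycloaddition needs.

Step 9
Reactants: 11 (2S)-2-(2,2-dimethyl-2H-chromen-6-yl)-5-(phenylsulfinyl)-2,3-dihydro-4H-pyran-4-one; 16 (1E,3Z)-1-methoxy-7-methyl-3-[(trimethylsilyl)oxy]octa-1,3,6-triene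
Product: 20 (2S)-2-(2,2-dimethyl-2H-chromen-6-yl)-7-hydroxy-8-(3-methylbut-2-en-1-yl)-2,3-dihydro-4H-chromen-4-one, via cycloadduct 17 (not isolated), via sulfinyl enone 18 (not isolated), via dienone tautomer 19 (not isolated)
Conditions: 16 (2 equiv), ZnCl2 (10 mol %), CH2Cl2, −20 °C to rt; CSA (cat.), 0 °C; then NaHCO3, toluene, 80 °C
Reagents that add atoms: none
Why: Proposed new method: the C5=C6 bond of 11 is polarised by both the C4 carbonyl and the sulfinyl group (C6 electrophilic), and 16 is a 1-methoxy-3-silyloxydiene whose most nucleophilic end is the prenyl-bearing C4, so a ZnCl2-chelated, asynchronous Diels–Alder reaction should join diene C4 to C6 and diene C1 to C5 of 11 and give 17, closing ring A as a six-membered carbocycle by [4+2] cycloaddition (bonds C8–C8a and C4a–C5 of 20). The closest known reaction type is the cycloaddition of 1-alkoxy-3-silyloxydienes to α-sulfinyl enones, sulfinyl quinones and 3-acceptor-substituted chromones, where thermal loss of the sulfoxide makes the enone an alkyne equivalent; it has not been shown on a 5-sulfinyl-2,3-dihydropyran-4-one or with a 4-alkyl diene of this kind. Catalytic acid then removes the silyl group and methanol from 17 by β-elimination to give enone 18, in which C5 is sp2 and the only hydrogen left cis and β to sulfur is H-8a; syn-elimination of benzenesulfenic acid at 80 °C should therefore form C4a=C8a, and the resulting dienone 19 enolises to phenol 20. No new stereocentre survives: the centres made at C4a, C5, C8, C8a and the sulfur centre are all erased, so facial and endo/exo selectivity do not matter. C2 is a spectator whose bonds are not touched, and the medium stays acidic to neutral so that ring C cannot open by retro-oxa-Michael reaction. The selectivities needed are the regiochemistry of the cycloaddition, secured by matched polarity (donor-substituted diene terminus to the oxygen-bearing enone β-carbon), which places the prenyl group at C8 and the hydroxyl at C7 by construction, and the order of the two eliminations, secured by running the cycloaddition cold and removing methanol before the sulfoxide is heated. Both leaving groups are built in, so aromatisation needs no oxidant and the phenol appears without a protecting group.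

## Compound list

1 | 4-hydroxyacetophenone | CC(=O)c1ccc(O)cc1 | starting material
2 | 3-chloro-3-methylbut-1-yne | C#CC(C)(C)Cl | starting material
3 | 1-{4-[(2-methylbut-3-yn-2-yl)oxy]phenyl}ethan-1-one | CC(=O)c1ccc(OC(C)(C)C#C)cc1 | intermediate
4 | 1-(2,2-dimethyl-2H-chromen-6-yl)ethan-1-one | CC(=O)c1ccc2c(c1)C=CC(C)(C)O2 | intermediate
5 | ethyl 3-(2,2-dimethyl-2H-chromen-6-yl)-3-oxopropanoate | CCOC(=O)CC(=O)c1ccc2c(c1)C=CC(C)(C)O2 | intermediate
6 | ethyl (3S)-3-(2,2-dimethyl-2H-chromen-6-yl)-3-hydroxypropanoate | CCOC(=O)C[C@H](O)c1ccc2c(c1)C=CC(C)(C)O2 | intermediate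
7 | methyl phenyl sulfoxide (racemic) | CS(=O)c1ccccc1 | starting material
8 | (phenylsulfinyl)methyllithium | [Li]CS(=O)c1ccccc1 | intermediate (not isolated)
9 | (4S)-4-(2,2-dimethyl-2H-chromen-6-yl)-4-hydroxy-1-(phenylsulfinyl)butan-2-one (both sulfur epimers) | O=C(CS(=O)c1ccccc1)C[C@H](O)c1ccc2c(c1)C=CC(C)(C)O2 | intermediate
10 | (5S)-1-(dimethylamino)-5-(2,2-dimethyl-2H-chromen-6-yl)-5-hydroxy-2-(phenylsulfinyl)pent-1-en-3-one | CN(C)C=C(S(=O)c1ccccc1)C(=O)C[C@H](O)c1ccc2c(c1)C=CC(C)(C)O2 | intermediate (not isolated)
11 | (2S)-2-(2,2-dimethyl-2H-chromen-6-yl)-5-(phenylsulfinyl)-2,3-dihydro-4H-pyran-4-one (both sulfur epimers) | O=C1C[C@@H](c2ccc3c(c2)C=CC(C)(C)O3)OC=C1S(=O)c1ccccc1 | intermediate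
12 | (3E)-4-methoxybut-3-en-2-one | CO/C=C/C(C)=O | starting material
13 | 1-bromo-3-methylbut-2-ene | CC(C)=CCBr | starting material
14 | lithium (3E)-4-methoxybuta-1,3-dien-2-olate | [Li]OC(=C)/C=C/OC | intermediate (not isolated)
15 | (1E)-1-methoxy-7-methylocta-1,6-dien-3-one | CO/C=C/C(=O)CCC=C(C)C | intermediate
16 | (1E,3Z)-1-methoxy-7-methyl-3-[(trimethylsilyl)oxy]octa-1,3,6-triene | CO/C=C/C(O[Si](C)(C)C)=C/CC=C(C)C | intermediate
17 | (2S)-2-(2,2-dimethyl-2H-chromen-6-yl)-5-methoxy-8-(3-methylbut-2-en-1-yl)-4a-(phenylsulfinyl)-7-[(trimethylsilyl)oxy]-2,3,4a,5,8,8a-hexahydro-4H-chromen-4-one (stereoisomer mixture at C4a, C5, C8, C8a and S) | CC(C)=CCC1C(O[Si](C)(C)C)=CC(OC)C2(S(=O)c3ccccc3)C(=O)C[C@@H](c3ccc4c(c3)C=CC(C)(C)O4)OC12 | intermediate (not isolated)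
18 | (2S)-2-(2,2-dimethyl-2H-chromen-6-yl)-8-(3-methylbut-2-en-1-yl)-4a-(phenylsulfinyl)-2,3,8,8a-tetrahydro-4H-chromene-4,7(4aH)-dione (stereoisomer mixture at C4a, C8, C8a and S) | CC(C)=CCC1C(=O)C=CC2(S(=O)c3ccccc3)C(=O)C[C@@H](c3ccc4c(c3)C=CC(C)(C)O4)OC12 | intermediate (not isolated)
19 | (2S)-2-(2,2-dimethyl-2H-chromen-6-yl)-8-(3-methylbut-2-en-1-yl)-2,3-dihydro-4H-chromene-4,7(8H)-dione | CC(C)=CCC1C(=O)C=CC2=C1O[C@H](c1ccc3c(c1)C=CC(C)(C)O3)CC2=O | intermediate (not isolated)
20 | (2S)-2-(2,2-dimethyl-2H-chromen-6-yl)-7-hydroxy-8-(3-methylbut-2-en-1-yl)-2,3-dihydro-4H-chromen-4-one | CC(C)=CCc1c(O)ccc2c1O[C@H](c1ccc3c(c1)C=CC(C)(C)O3)CC2=O | target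

## Step count and risk

Total: 9 steps. Longest linear sequence: 7 steps (1, 2, 3, 4, 5, 6, 9); steps 7 and 8 form the second branch.

**Step 9 (key step).** Four processes could defeat it:
- The cycloaddition may be slow, because O1 donates into the enone, and the diene may decompose first.
- Sulfenic acid may be lost thermally towards C5–H before methanol has left, which gives a ring that cannot aromatise.
- An inverse-demand hetero-cycloaddition across O=C4–C5=C6 may compete.
- Acid may ionise the C2–O1 bond, whose benzylic cation is stabilised by the para oxygen, with loss of configuration.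

Fallback (known chemistry): the aryl-transfer disconnection of Alternative 2, setting out from 13 and 2 and returning at 20.
- 2,4-Dihydroxyacetophenone is C-prenylated with 13 (aq. KOH) and the isomers are separated to give 1-[2,4-dihydroxy-3-(3-methylbut-2-en-1-yl)phenyl]ethan-1-one F1.
- The non-chelated hydroxyl is protected (MOMCl, K2CO3) to give 1-[2-hydroxy-4-(methoxymethoxy)-3-(3-methylbut-2-en-1-yl)phenyl]ethan-1-one F2.
- Condensation with the formamide acetal and mild acid closes 7-(methoxymethoxy)-8-(3-methylbut-2-en-1-yl)-4H-chromen-4-one F3.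
- 4-Bromophenol is etherified with 2 as in step 1 to 1-bromo-4-[(2-methylbut-3-yn-2-yl)oxy]benzene F4 and rearranged as in step 2 to 6-bromo-2,2-dimethyl-2H-chromene F5.
- Bromine–lithium exchange (n-BuLi) and B(OiPr)3 give (2,2-dimethyl-2H-chromen-6-yl)boronic acid F6.
- Enantioselective conjugate addition of F6 to F3 (Pd(OCOCF3)2, the tert-butyl pyridine-oxazoline ligand of the hand that gives the (2S) product, NH4PF6, 1,2-dichloroethane/H2O, 60 °C) gives (2S)-2-(2,2-dimethyl-2H-chromen-6-yl)-7-(methoxymethoxy)-8-(3-methylbut-2-en-1-yl)-2,3-dihydro-4H-chromen-4-one F7.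
- Brief HCl in MeOH frees 20.

**Step 6.** Dehydration of the electron-rich benzylic carbinol, by enolisation towards C3 or by ionisation once acid is added, may outrun ring closure, or the carbinol may lose configuration. Fallback, from 9 back to 11: the closure is separated from the condensation and run as an acid-triggered deprotective cyclisation.
- Silylation (TBSCl, imidazole) gives (4S)-4-[(tert-butyldimethylsilyl)oxy]-4-(2,2-dimethyl-2H-chromen-6-yl)-1-(phenylsulfinyl)butan-2-one F8.
- Condensation with the formamide acetal is driven to completion and (5S)-5-[(tert-butyldimethylsilyl)oxy]-1-(dimethylamino)-5-(2,2-dimethyl-2H-chromen-6-yl)-2-(phenylsulfinyl)pent-1-en-3-one F9 is isolated.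
- HF·pyridine unmasks the alcohol in a medium in which it closes at once onto the protonated enaminone, giving 11.

**Step 7.** Proton exchange between product and enolate may lead to double alkylation, 14 may add in a conjugate sense to unreacted 12, and some SN2' attack may occur. Fallback, from 13 back to 15: the chain is built first and the methoxyvinyl end added last.
- Alkylation of ethyl acetoacetate with 13 (NaOEt) gives ethyl 2-acetyl-5-methylhex-4-enoate F10.
- Saponification and decarboxylation give 6-methylhept-5-en-2-one F11, which is also an article of commerce.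
- Kinetic formylation (LDA; ethyl formate) gives (1Z)-1-hydroxy-7-methylocta-1,6-dien-3-one F12.
- O-Methylation (Me2SO4, K2CO3, acetone) gives 15.

**Step 5.** The basic carbanion 8 may enolise the ester and stall the acylation, or the lithium alkoxide may fragment by retro-aldol reaction on warming. Fallback, from 6 back to 9: the acyl donor is changed in a separate step.
- MeNH(OMe)·HCl and i-PrMgCl convert 6 into (3S)-3-(2,2-dimethyl-2H-chromen-6-yl)-3-hydroxy-N-methoxy-N-methylpropanamide F13.
- Addition of 8 stops at a chelated tetrahedral intermediate, with no alkoxide leaving group and no condensation equilibrium; work-up gives 9.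

## Further compounds

F1 | step 9 | 1-[2,4-dihydroxy-3-(3-methylbut-2-en-1-yl)phenyl]ethan-1-one | CC(=O)c1ccc(O)c(CC=C(C)C)c1O
F2 | step 9 | 1-[2-hydroxy-4-(methoxymethoxy)-3-(3-methylbut-2-en-1-yl)phenyl]ethan-1-one | CC(=O)c1ccc(OCOC)c(CC=C(C)C)c1O
F3 | step 9 | 7-(methoxymethoxy)-8-(3-methylbut-2-en-1-yl)-4H-chromen-4-one | COCOc1ccc2c(c1CC=C(C)C)occc2=O
F4 | step 9 | 1-bromo-4-[(2-methylbut-3-yn-2-yl)oxy]benzene | C#CC(C)(C)Oc1ccc(Br)cc1
F5 | step 9 | 6-bromo-2,2-dimethyl-2H-chromene | CC1(C)C=Cc2cc(Br)ccc2O1
F6 | step 9 | (2,2-dimethyl-2H-chromen-6-yl)boronic acid | OB(O)c1ccc2c(c1)C=CC(C)(C)O2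
F7 | step 9 | (2S)-2-(2,2-dimethyl-2H-chromen-6-yl)-7-(methoxymethoxy)-8-(3-methylbut-2-en-1-yl)-2,3-dihydro-4H-chromen-4-one | COCOc1ccc2c(c1CC=C(C)C)O[C@H](c1ccc3c(c1)C=CC(C)(C)O3)CC2=O
F8 | step 6 | (4S)-4-[(tert-butyldimethylsilyl)oxy]-4-(2,2-dimethyl-2H-chromen-6-yl)-1-(phenylsulfinyl)butan-2-one | O=C(CS(=O)c1ccccc1)C[C@H](O[Si](C)(C)C(C)(C)C)c1ccc2c(c1)C=CC(C)(C)O2
F9 | step 6 | (5S)-5-[(tert-butyldimethylsilyl)oxy]-1-(dimethylamino)-5-(2,2-dimethyl-2H-chromen-6-yl)-2-(phenylsulfinyl)pent-1-en-3-one | CN(C)C=C(S(=O)c1ccccc1)C(=O)C[C@H](O[Si](C)(C)C(C)(C)C)c1ccc2c(c1)C=CC(C)(C)O2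
F10 | step 7 | ethyl 2-acetyl-5-methylhex-4-enoate | CCOC(=O)C(CC=C(C)C)C(C)=O
F11 | step 7 | 6-methylhept-5-en-2-one | CC(=O)CCC=C(C)C
F12 | step 7 | (1Z)-1-hydroxy-7-methylocta-1,6-dien-3-one | O/C=C\C(=O)CCC=C(C)C
F13 | step 5 | (3S)-3-(2,2-dimethyl-2H-chromen-6-yl)-3-hydroxy-N-methoxy-N-methylpropanamide | CON(C)C(=O)C[C@H](O)c1ccc2c(c1)C=CC(C)(C)O2
A1 | alternative 1 | (2E)-3-(2,2-dimethyl-2H-chromen-6-yl)-1-[2-hydroxy-4-(methoxymethoxy)-3-(3-methylbut-2-en-1-yl)phenyl]prop-2-en-1-one | COCOc1ccc(C(=O)/C=C/c2ccc3c(c2)C=CC(C)(C)O3)c(O)c1CC=C(C)C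
A2 | alternative 2 | 7-(methoxymethoxy)-8-(3-methylbut-2-en-1-yl)-4H-chromen-4-one | COCOc1ccc2c(c1CC=C(C)C)occc2=O
A3 | alternative 2 | (2,2-dimethyl-2H-chromen-6-yl)boronic acid | OB(O)c1ccc2c(c1)C=CC(C)(C)O2
A4 | alternative 3 | 2-(3-methylbut-2-en-1-yl)cyclohexane-1,3-dione | CC(C)=CCC1C(=O)CCCC1=O
A5 | alternative 3 | (2S)-2-(2,2-dimethyl-2H-chromen-6-yl)-7-methoxy-8-(3-methylbut-2-en-1-yl)-2,3,5,6-tetrahydro-4H-chromen-4-one | COC1=C(CC=C(C)C)C2=C(CC1)C(=O)C[C@@H](c1ccc3c(c1)C=CC(C)(C)O3)O2
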